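The data were computed with constants of no real substance, noise included.

You are the chemist at the bench with the delta run in hand, and you must say what stands in a flask of twice the substrate concentration after much longer.

- delta: substrate 0.050 M; reagent 0.50 equiv; run made earlier
- flask: substrate 0.10 M; reagent 0.500 equiv; time 30 min

- delta (time / min: target / %, isomer of the product A / %): 0.667: 4.6, 0.5; 2.00: 10.3, 0.6; 3.00: 11.5, 1.2; 5.00: 12.9, 1.1; 6.00: 13.4, 0.7; 10.0: 13.1, 1.4

(scatter of a reading: 0.3 percentage points)



1. concentration of target at 30 min, in M
2. concentration of isomer of the product A at 30 min, in M
3. concentration of isomer of the product B at 30 min, in M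
4. concentration of reagent at 30 min, in M

Reagent is the limiting reagent here, so follow its fate. I count what substrate has not captured, using a quantity I call the capture odds: reagent taken up by substrate over reagent not taken up. In the delta run the last readings average:

target 13.1%, isomer of the product A 1.07%

captured share of reagent = 28.4%, share left uncaptured = 71.6%

capture odds = 0.397

This counts no isomer of the product B. If the rival loss of reagent ignores substrate, the odds scale with substrate:

flask odds = 0.793, captured share = 44.2%

c(target) = 0.0205 M

That scaling is the weak link. A rival of the same order as capture leaves the odds unchanged, and my c(target) becomes 0.0131 M. I commit to the first figure and keep the second as the low end.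

The forecast gave 0.0138 M, 0.0011 M, 0.0345 M and 6.000 × 10⁻⁴ M for target, isomer of the product A, isomer of the product B and reagent: “The simplest reading is that the reagent is used up and the unmeasured isomer B takes the remainder”.

The flask gives 0.0139 M, 0.00409 M, 0.0170 M and 0.00493 M.

    substrate + reagent ⇌ target (K = 49.0 L mol⁻¹, k = 0.0675 L mol⁻¹ s⁻¹)
    substrate + reagent ⇌ isomer of the product A (K = 337 L mol⁻¹, k = 0.00389 L mol⁻¹ s⁻¹)
    reagent ⇌ dormant form (K = 1.90, k = 0.00668 s⁻¹)
    target ⇌ isomer of the product B (K = 2.50, k = 7.42 × 10⁻⁴ s⁻¹)

At 3.00 min this flask has 78.5% substrate left and target at 18.4%, so its capture odds are 0.754. At 30 min target is made more slowly than it is used up, at 0.452 of that rate, and it stands at 13.9%.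

For the neighbour flask with 1.20 equiv of reagent, I try the flask odds of 0.793 as an untested estimate: a captured share of 44.2% of that reagent charge gives substrate left = 47.0%. That neighbour flask holds 32.9% substrate at 30 min, so its capture odds are 1.27, higher than the trial value.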